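Ring C, the hexasubstituted hydroxy-p-quinone (C8, C9, C11–C14; oxygen on C11, C12 and C14, isopropyl on C13) that shares the C8=C9 bond with ring B, is traced back to a squaric-acid-derived four-membered ring. One thermolysis unravels a 4-hydroxycyclobutenone to a ketene flanked by two alkenes, bonds the ketene carbon (C14) to C8 by 6π closure and aromatises, so the whole hydroquinone ring appears in a single operation with every substituent in place. The precursor carries this cyclobutenone on C9 of an (R)-carvone-derived ring B cyclohexene in which C5, C7 and C10 are already set. Triethylsilyl ethers at C7 and C3 later allow one chromic acid step to deliver quinone, ketone and acid.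

Key step: step 11

Remark: atoms are numbered as in the abietane skeleton (C1–C3 = chain on C10, C4 = isopropenyl carbon on C5, ring B = C5–C10, ring C = C8, C9, C11–C14); the target is the (5S,10S) enantiomer, which is the one reached from (R)-carvone, and the chain is carried as a silyl ether so that no ester is present when the C9 lithium reagent is made.

Step 1
Reactants: 1 (R)-carvone
Product: 4 (1R)-4-methyl-5-oxocyclohex-3-en-1-yl acetate, via methoxy hydroperoxide 2 (not isolated), via peroxyacetate 3 (not isolated)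
Conditions: O3, CH2Cl2–MeOH, −78 °C; then Ac2O, Et3N, DMAP (cat.), −78 °C → rt
Reagents that add atoms: ozone, [O-][O+]=O; methanol, CO
Why: Ozonolysis of the electron-rich isopropenyl alkene in methanol (the conjugated enone reacts far more slowly) should give 2, whose acetylation to 3 triggers a Criegee rearrangement in which the ring carbon migrates from carbon to oxygen with retention, so the (R) centre of 1 becomes the future C7 carbinol centre unchanged.

Step 2
Reactants: 4 (1R)-4-methyl-5-oxocyclohex-3-en-1-yl acetate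
Product: 5 (5R)-5-hydroxy-2-methylcyclohex-2-en-1-one
Conditions: K2CO3 (cat.), MeOH, 0 °C
Reagents that add atoms: none
Why: Carbonate-catalysed methanolysis (transesterification) removes the acetate under conditions cold and brief enough to outrun β-elimination towards o-cresol, and the stereocentre is not touched.

Step 3
Reactants: 5 (5R)-5-hydroxy-2-methylcyclohex-2-en-1-one
Product: 6 (5R)-2-methyl-5-(triethylsilyloxy)cyclohex-2-en-1-one
Conditions: Et3SiCl, imidazole, CH2Cl2, 0 °C → rt
Reagents that add atoms: chlorotriethylsilane, CC[Si](Cl)(CC)CC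
Why: Imidazole-promoted silylation of a secondary alcohol; triethylsilyl is chosen because it survives the organometallic steps yet is cleaved by aqueous chromic acid in the operation that later oxidises C7.

Step 4
Reactants: 6 (5R)-2-methyl-5-(triethylsilyloxy)cyclohex-2-en-1-one; 7 isopropenylmagnesium bromide; 8 allyl iodide
Product: 10 (2S,3S,5R)-2-methyl-2-(prop-2-en-1-yl)-3-(prop-1-en-2-yl)-5-(triethylsilyloxy)cyclohexan-1-one, via bromomagnesium enolate 9 (not isolated)
Conditions: CuBr·SMe2 (20 mol%), THF, −78 → −40 °C; then 8, DMPU, −40 °C → rt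
Reagents that add atoms: none
Why: Copper-catalysed conjugate addition of the Grignard reagent should place the isopropenyl group on the β-carbon (C5) anti to the 1,3-related C7 silyloxy group (axial attack on the half-chair), and the regiodefined enolate 9 is then C-allylated on the face opposite the new isopropenyl group, so the quaternary C10 forms with allyl trans and methyl cis to isopropenyl in one tandem conjugate addition–enolate alkylation.

Step 5
Reactants: 10 (2S,3S,5R)-2-methyl-2-(prop-2-en-1-yl)-3-(prop-1-en-2-yl)-5-(triethylsilyloxy)cyclohexan-1-one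
Product: 12 (3R,5S,6S)-6-methyl-6-(prop-2-en-1-yl)-5-(prop-1-en-2-yl)-3-(triethylsilyloxy)cyclohex-1-en-1-yl trifluoromethanesulfonate, via potassium enolate 11 (not isolated)
Conditions: KN(SiMe3)2, THF, −78 °C; then PhNTf2, −78 → 0 °C
Reagents that add atoms: N-phenylbis(trifluoromethanesulfonimide), O=S(=O)(N(c1ccccc1)S(=O)(=O)C(F)(F)F)C(F)(F)F
Why: Because C10 is quaternary only C8 can be deprotonated, so a single enolate 11 forms and is O-sulfonylated to the C8=C9 enol triflate (enol triflate formation), the low temperature and short enolate lifetime suppressing E1cB loss of the C7 silyloxy group.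

Step 6
Reactants: 12 (3R,5S,6S)-6-methyl-6-(prop-2-en-1-yl)-5-(prop-1-en-2-yl)-3-(triethylsilyloxy)cyclohex-1-en-1-yl trifluoromethanesulfonate
Product: 14 (3R,5S,6S)-6-(3-hydroxypropyl)-6-methyl-5-(prop-1-en-2-yl)-3-(triethylsilyloxy)cyclohex-1-en-1-yl trifluoromethanesulfonate, via alkylborane 13 (not isolated)
Conditions: (Sia)2BH (from BH3·THF and 2-methylbut-2-ene), THF, 0 °C; then NaBO3·4H2O, THF–H2O, rt
Reagents that add atoms: sodium perborate, [Na+].[O-]OB=O
Why: Hydroboration–oxidation with the bulky dialkylborane should add boron to the terminal carbon of the monosubstituted allyl alkene much faster than to the 1,1-disubstituted isopropenyl group or the electron-poor enol triflate, and mildly basic perborate converts the C–B bond of 13 into C–OH without hydrolysing the triflate or the silyl ether.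

Step 7
Reactants: 14 (3R,5S,6S)-6-(3-hydroxypropyl)-6-methyl-5-(prop-1-en-2-yl)-3-(triethylsilyloxy)cyclohex-1-en-1-yl trifluoromethanesulfonate
Product: 15 (3R,5S,6S)-6-methyl-5-(prop-1-en-2-yl)-3-(triethylsilyloxy)-6-[3-(triethylsilyloxy)propyl]cyclohex-1-en-1-yl trifluoromethanesulfonate
Conditions: Et3SiCl, imidazole, CH2Cl2, 0 °C
Reagents that add atoms: chlorotriethylsilane, CC[Si](Cl)(CC)CC
Why: Routine silylation of the primary alcohol removes the only acidic proton before the organolithium step and gives C3 the same acid-labile protecting group as C7.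

Step 8
Reactants: 15 (3R,5S,6S)-6-methyl-5-(prop-1-en-2-yl)-3-(triethylsilyloxy)-6-[3-(triethylsilyloxy)propyl]cyclohex-1-en-1-yl trifluoromethanesulfonate
Product: 16 trimethyl{(3R,5S,6S)-6-methyl-5-(prop-1-en-2-yl)-3-(triethylsilyloxy)-6-[3-(triethylsilyloxy)propyl]cyclohex-1-en-1-yl}stannane
Conditions: (Me3Sn)2, Pd(PPh3)4 (5 mol%), LiCl, THF, 65 °C
Reagents that add atoms: hexamethylditin, C[Sn](C)(C)[Sn](C)(C)C
Why: Stille-type stannylation in which zerovalent palladium inserts into the alkenyl C9–O bond, chloride from LiCl enables transmetalation with the distannane and reductive elimination gives the C9 stannane, a reaction established for cyclohexenyl triflates next to quaternary carbons.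

Step 9
Reactants: 17 dimethyl squarate; 18 isopropylmagnesium chloride
Product: 21 3-methoxy-4-(propan-2-yl)cyclobut-3-ene-1,2-dione, via magnesium alkoxide 19 (not isolated), via trifluoroacetate 20 (not isolated)
Conditions: THF, −78 °C; then (CF3CO)2O, −78 °C → rt; aqueous work-up
Reagents that add atoms: water, O
Why: 1,2-Addition of the Grignard reagent to one squarate carbonyl gives 19, and trifluoroacetylation to 20 followed by aqueous work-up causes allylic ionisation and vinylogous hydrolysis with loss of methanol, the standard squarate-to-3-alkyl-4-alkoxycyclobutenedione transposition.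

Step 10
Reactants: 16 trimethyl{(3R,5S,6S)-6-methyl-5-(prop-1-en-2-yl)-3-(triethylsilyloxy)-6-[3-(triethylsilyloxy)propyl]cyclohex-1-en-1-yl}stannane; 21 3-methoxy-4-(propan-2-yl)cyclobut-3-ene-1,2-dione
Product: 23 4-hydroxy-3-methoxy-2-(propan-2-yl)-4-{(3R,5S,6S)-6-methyl-5-(prop-1-en-2-yl)-3-(triethylsilyloxy)-6-[3-(triethylsilyloxy)propyl]cyclohex-1-en-1-yl}cyclobut-2-en-1-one (both carbinol epimers), via alkenyllithium 22 (not isolated)
Conditions: MeLi, THF, −78 → −20 °C; then 21, THF, −78 °C; aq. NH4Cl
Reagents that add atoms: none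
Why: Tin–lithium exchange gives the C9 alkenyllithium 22 without moving the double bond, and carbonyl addition of this organolithium should occur at the ketone-like carbonyl of 21 flanked by the methoxy-bearing carbon and not at the less electrophilic vinylogous ester carbonyl, which fixes the later ring C substitution pattern; the new carbinol centre forms as both epimers, which is harmless because it becomes sp2 in step 11.

Step 11
Reactants: 23 4-hydroxy-3-methoxy-2-(propan-2-yl)-4-{(3R,5S,6S)-6-methyl-5-(prop-1-en-2-yl)-3-(triethylsilyloxy)-6-[3-(triethylsilyloxy)propyl]cyclohex-1-en-1-yl}cyclobut-2-en-1-one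
Product: 26 (5S,6S,8R)-3-methoxy-5-methyl-2-(propan-2-yl)-6-(prop-1-en-2-yl)-8-(triethylsilyloxy)-5-[3-(triethylsilyloxy)propyl]-5,6,7,8-tetrahydronaphthalene-1,4-diol, via dienylketene 24 (not isolated), via cyclohexadienone 25 (not isolated)
Conditions: degassed toluene, 110 °C, argon
Reagents that add atoms: none
Why: On heating, the σ bond between the carbonyl carbon and the carbinol carbon of the cyclobutenone opens in a conrotatory 4π electrocyclic step, and because the donor hydroxyl turns outward the C9 alkenyl group sits on the inside, beside the ketene of 24. A thermally allowed disrotatory 6π electrocyclisation of the ketene C=C, the C12=C11 enol ether and the C9=C8 alkene then bonds the ketene carbon (C14) to C8 and closes ring C as dienone 25, whose C8 hydrogen shifts to oxygen to give the aromatic hydroquinone 26. The closest known reaction type is the Moore rearrangement of 4-alkenyl- and 4-aryl-4-hydroxycyclobutenones made from squaric esters. No stereocentre is created: the carbinol carbon and the transient C8 centre both end sp2, so both epimers of 23 converge, and C5, C7 and C10 are not involved. The step needs outward rotation of the hydroxyl (torquoselectivity, secured by the oxygen lone pairs of that substituent) and the correct placement of oxygen at C11, C12 and C14 and of isopropyl at C13, which is already built into 23 by the regiochemistry of step 10. Loss of four-membered-ring strain and the gain of aromaticity make the cascade irreversible at a temperature that the silyl ethers and the isopropenyl group tolerate.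

Step 12
Reactants: 26 (5S,6S,8R)-3-methoxy-5-methyl-2-(propan-2-yl)-6-(prop-1-en-2-yl)-8-(triethylsilyloxy)-5-[3-(triethylsilyloxy)propyl]-5,6,7,8-tetrahydronaphthalene-1,4-diol
Product: 29 3-[(1S,2S)-7-methoxy-1-methyl-4,5,8-trioxo-6-(propan-2-yl)-2-(prop-1-en-2-yl)-1,2,3,4,5,8-hexahydronaphthalen-1-yl]propanoic acid, via quinone bis-silyl ether 27 (not isolated), via quinone diol 28 (not isolated)
Conditions: CrO3, aq. H2SO4, acetone, 0 °C → rt (crude 26 used directly)
Reagents that add atoms: water, O
Why: Jones oxidation in which chromic acid converts the hydroquinone into p-quinone 27 at once, the aqueous acid strips both triethylsilyl ethers to diol 28, and the C7 secondary and C3 primary alcohols are then oxidised to ketone and carboxylic acid, while the methoxyquinone, the isopropenyl alkene and the non-epimerisable C5 and C10 centres should be unaffected.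

Step 13
Reactants: 29 3-[(1S,2S)-7-methoxy-1-methyl-4,5,8-trioxo-6-(propan-2-yl)-2-(prop-1-en-2-yl)-1,2,3,4,5,8-hexahydronaphthalen-1-yl]propanoic acid
Product: 30 methyl 3-[(1S,2S)-7-methoxy-1-methyl-4,5,8-trioxo-6-(propan-2-yl)-2-(prop-1-en-2-yl)-1,2,3,4,5,8-hexahydronaphthalen-1-yl]propanoate
Conditions: MeI, KHCO3, DMF, rt
Reagents that add atoms: iodomethane, CI
Why: SN2 O-methylation of the potassium carboxylate (carboxylate alkylation) is unambiguous here because no quinone hydroxyl is free at this stage.

Step 14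
Reactants: 30 methyl 3-[(1S,2S)-7-methoxy-1-methyl-4,5,8-trioxo-6-(propan-2-yl)-2-(prop-1-en-2-yl)-1,2,3,4,5,8-hexahydronaphthalen-1-yl]propanoate
Product: 31 methyl 3-[(1S,2S)-7-hydroxy-1-methyl-4,5,8-trioxo-6-(propan-2-yl)-2-(prop-1-en-2-yl)-1,2,3,4,5,8-hexahydronaphthalen-1-yl]propanoate (CNP0308749.1)
Conditions: LiOH (1.05 equiv), THF–H2O, 0 °C; then 1 M HCl
Reagents that add atoms: lithium hydroxide, [Li+].[OH-]
Why: Hydroxide should add to C12 of the strongly electron-poor ene-trione and expel methoxide (addition–elimination, the saponification of a vinylogous ester), a process expected to be faster than attack at the unactivated methyl ester and one that consumes the single equivalent of base by forming the non-basic hydroxyquinone anion, which acidification converts into the target.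

Compound list
1 | (R)-carvone, (5R)-2-methyl-5-(prop-1-en-2-yl)cyclohex-2-en-1-one | CC1=CC[C@H](CC1=O)C(=C)C | starting material
2 | (5R)-5-(1-hydroperoxy-1-methoxyethyl)-2-methylcyclohex-2-en-1-one (methoxy hydroperoxide, epimers at the new carbon) | CC1=CC[C@H](CC1=O)C(C)(OC)OO | intermediate
3 | peroxyacetate of 2 | CC1=CC[C@H](CC1=O)C(C)(OC)OOC(C)=O | intermediate
4 | (1R)-4-methyl-5-oxocyclohex-3-en-1-yl acetate | CC1=CC[C@H](CC1=O)OC(C)=O | intermediate
5 | (5R)-5-hydroxy-2-methylcyclohex-2-en-1-one | CC1=CC[C@H](CC1=O)O | intermediate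
6 | (5R)-2-methyl-5-(triethylsilyloxy)cyclohex-2-en-1-one | CC1=CC[C@H](CC1=O)O[Si](CC)(CC)CC | intermediate
7 | isopropenylmagnesium bromide | C=C(C)[Mg]Br | starting material
8 | allyl iodide (3-iodoprop-1-ene) | C=CCI | starting material
9 | bromomagnesium enolate of the conjugate adduct (isopropenyl trans to the silyloxy group) | C=C(C)[C@@H]1C[C@@H](O[Si](CC)(CC)CC)CC(O[Mg]Br)=C1C | intermediate
10 | (2S,3S,5R)-2-methyl-2-(prop-2-en-1-yl)-3-(prop-1-en-2-yl)-5-(triethylsilyloxy)cyclohexan-1-one | C=C(C)[C@@H]1C[C@@H](O[Si](CC)(CC)CC)CC(=O)[C@@]1(C)CC=C | intermediate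
11 | potassium C8–C9 enolate of 10 | C=C(C)[C@@H]1C[C@@H](O[Si](CC)(CC)CC)C=C([O-])[C@@]1(C)CC=C.[K+] | intermediate
12 | (3R,5S,6S)-6-methyl-6-(prop-2-en-1-yl)-5-(prop-1-en-2-yl)-3-(triethylsilyloxy)cyclohex-1-en-1-yl trifluoromethanesulfonate | C=C(C)[C@@H]1C[C@@H](O[Si](CC)(CC)CC)C=C(OS(=O)(=O)C(F)(F)F)[C@@]1(C)CC=C | intermediate
13 | bis(3-methylbutan-2-yl)borane adduct of 12 at the terminal allyl carbon | C=C(C)[C@@H]1C[C@@H](O[Si](CC)(CC)CC)C=C(OS(=O)(=O)C(F)(F)F)[C@@]1(C)CCCB(C(C)C(C)C)C(C)C(C)C | intermediate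
14 | (3R,5S,6S)-6-(3-hydroxypropyl)-6-methyl-5-(prop-1-en-2-yl)-3-(triethylsilyloxy)cyclohex-1-en-1-yl trifluoromethanesulfonate | C=C(C)[C@@H]1C[C@@H](O[Si](CC)(CC)CC)C=C(OS(=O)(=O)C(F)(F)F)[C@@]1(C)CCCO | intermediate
15 | (3R,5S,6S)-6-methyl-5-(prop-1-en-2-yl)-3-(triethylsilyloxy)-6-[3-(triethylsilyloxy)propyl]cyclohex-1-en-1-yl trifluoromethanesulfonate | C=C(C)[C@@H]1C[C@@H](O[Si](CC)(CC)CC)C=C(OS(=O)(=O)C(F)(F)F)[C@@]1(C)CCCO[Si](CC)(CC)CC | intermediate
16 | trimethyl{(3R,5S,6S)-6-methyl-5-(prop-1-en-2-yl)-3-(triethylsilyloxy)-6-[3-(triethylsilyloxy)propyl]cyclohex-1-en-1-yl}stannane | C=C(C)[C@@H]1C[C@@H](O[Si](CC)(CC)CC)C=C([Sn](C)(C)C)[C@@]1(C)CCCO[Si](CC)(CC)CC | intermediate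
17 | dimethyl squarate (3,4-dimethoxycyclobut-3-ene-1,2-dione) | COC1=C(OC)C(=O)C1=O | starting material
18 | isopropylmagnesium chloride | CC(C)[Mg]Cl | starting material
19 | chloromagnesium alkoxide of 4-hydroxy-2,3-dimethoxy-4-(propan-2-yl)cyclobut-2-en-1-one | COC1=C(OC)C(O[Mg]Cl)(C(C)C)C1=O | intermediate
20 | trifluoroacetate of 4-hydroxy-2,3-dimethoxy-4-(propan-2-yl)cyclobut-2-en-1-one | COC1=C(OC)C(OC(=O)C(F)(F)F)(C(C)C)C1=O | intermediate
21 | 3-methoxy-4-(propan-2-yl)cyclobut-3-ene-1,2-dione | COC1=C(C(C)C)C(=O)C1=O | intermediate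
22 | C9 alkenyllithium from 16 (same configuration) | C=C(C)[C@@H]1C[C@@H](O[Si](CC)(CC)CC)C=C([Li])[C@@]1(C)CCCO[Si](CC)(CC)CC | intermediate
23 | 4-hydroxy-3-methoxy-2-(propan-2-yl)-4-{(3R,5S,6S)-6-methyl-5-(prop-1-en-2-yl)-3-(triethylsilyloxy)-6-[3-(triethylsilyloxy)propyl]cyclohex-1-en-1-yl}cyclobut-2-en-1-one (both carbinol epimers) | C=C(C)[C@@H]1C[C@@H](O[Si](CC)(CC)CC)C=C(C2(O)C(OC)=C(C(C)C)C2=O)[C@@]1(C)CCCO[Si](CC)(CC)CC | intermediate
24 | dienylketene (C9 and C13 cis across C11=C12) | C=C(C)[C@@H]1C[C@@H](O[Si](CC)(CC)CC)C=C(/C(O)=C(OC)\C(C(C)C)=C=O)[C@@]1(C)CCCO[Si](CC)(CC)CC | intermediate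
25 | cyclohexa-2,4-dienone with sp3 C8 (C8 epimers) | C=C(C)[C@@H]1C[C@@H](O[Si](CC)(CC)CC)C2C(=O)C(C(C)C)=C(OC)C(O)=C2[C@@]1(C)CCCO[Si](CC)(CC)CC | intermediate
26 | (5S,6S,8R)-3-methoxy-5-methyl-2-(propan-2-yl)-6-(prop-1-en-2-yl)-8-(triethylsilyloxy)-5-[3-(triethylsilyloxy)propyl]-5,6,7,8-tetrahydronaphthalene-1,4-diol | C=C(C)[C@@H]1C[C@@H](O[Si](CC)(CC)CC)c2c(O)c(C(C)C)c(OC)c(O)c2[C@@]1(C)CCCO[Si](CC)(CC)CC | intermediate
27 | (5S,6S,8R)-3-methoxy-5-methyl-2-(propan-2-yl)-6-(prop-1-en-2-yl)-8-(triethylsilyloxy)-5-[3-(triethylsilyloxy)propyl]-5,6,7,8-tetrahydronaphthalene-1,4-dione | C=C(C)[C@@H]1C[C@@H](O[Si](CC)(CC)CC)C2=C(C(=O)C(OC)=C(C(C)C)C2=O)[C@@]1(C)CCCO[Si](CC)(CC)CC | intermediate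
28 | (5S,6S,8R)-8-hydroxy-5-(3-hydroxypropyl)-3-methoxy-5-methyl-2-(propan-2-yl)-6-(prop-1-en-2-yl)-5,6,7,8-tetrahydronaphthalene-1,4-dione | C=C(C)[C@@H]1C[C@@H](O)C2=C(C(=O)C(OC)=C(C(C)C)C2=O)[C@@]1(C)CCCO | intermediate
29 | 3-[(1S,2S)-7-methoxy-1-methyl-4,5,8-trioxo-6-(propan-2-yl)-2-(prop-1-en-2-yl)-1,2,3,4,5,8-hexahydronaphthalen-1-yl]propanoic acid | C=C(C)[C@@H]1CC(=O)C2=C(C(=O)C(OC)=C(C(C)C)C2=O)[C@@]1(C)CCC(=O)O | intermediate
30 | methyl 3-[(1S,2S)-7-methoxy-1-methyl-4,5,8-trioxo-6-(propan-2-yl)-2-(prop-1-en-2-yl)-1,2,3,4,5,8-hexahydronaphthalen-1-yl]propanoate | C=C(C)[C@@H]1CC(=O)C2=C(C(=O)C(OC)=C(C(C)C)C2=O)[C@@]1(C)CCC(=O)OC | intermediate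
31 | methyl 3-[(1S,2S)-7-hydroxy-1-methyl-4,5,8-trioxo-6-(propan-2-yl)-2-(prop-1-en-2-yl)-1,2,3,4,5,8-hexahydronaphthalen-1-yl]propanoate (CNP0308749.1) | C=C(C)[C@@H]1CC(=O)C2=C(C(=O)C(O)=C(C(C)C)C2=O)[C@@]1(C)CCC(=O)OC | target

Total step count: 14. Longest linear sequence: 13 (steps 1–8 and 10–14); step 9 is a one-step branch.

Steps most likely to fail

1. Step 11 (key step). What may go wrong: interception of the ketene by the free carbinol oxygen (closure to a butenolide if the hydroxyl turns inward), or thermal loss of the C7 silyloxy group from the free ortho-hydroxybenzylic hydroquinone. Fallback: the cascade is run on a capped carbinol. From 23, TMSOTf and 2,6-lutidine in CH2Cl2 at −78 °C should give the trimethylsilyl ether F1. Heating F1 in toluene follows the same 4π/6π path with no hydroxyl available to trap the ketene and should give the C11 O-silylated hydroquinone F2. Under the conditions of step 12, F2 loses all three silyl groups and is oxidised, rejoining the route at 29.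

2. Step 10. What may go wrong: slow tin–lithium exchange at the hindered C9 position, and proton transfer from the isopropyl methine of 21 to the strongly basic alkenyllithium in place of carbonyl addition. Fallback: a different exchange and a different metal. From 16, iododestannylation (I2, CH2Cl2, 0 °C) should give the C9 alkenyl iodide F3. Irreversible iodine–lithium exchange (t-BuLi, Et2O, −78 °C) regenerates 22, which is transmetalated with anhydrous CeCl3 to the far less basic alkenylcerium dichloride F4. Addition of F4 to 21 at −78 °C returns to 23.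

3. Step 14. What may go wrong: competing saponification of the C3 methyl ester, or base-induced degradation of the ene-trione, so that the selective exchange at C12 is lost. Fallback: the last two operations are inverted so that no ester is present when base is used. From 29, excess aqueous NaOH in THF followed by acidification should give the 12-hydroxyquinone keto acid F5. Fischer esterification (MeOH, cat. TsOH, rt), which should convert the carboxylic acid but not the hindered, hydrogen-bonded vinylogous acid at C12, then gives 31 directly.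

Further compounds
F1 | step 11 | trimethylsilyl ether of 23 (4-trimethylsilyloxycyclobutenone, both epimers) | C=C(C)[C@@H]1C[C@@H](O[Si](CC)(CC)CC)C=C(C2(O[Si](C)(C)C)C(OC)=C(C(C)C)C2=O)[C@@]1(C)CCCO[Si](CC)(CC)CC
F2 | step 11 | C11 O-trimethylsilyl ether of hydroquinone 26 (free phenol at C14) | C=C(C)[C@@H]1C[C@@H](O[Si](CC)(CC)CC)c2c(O)c(C(C)C)c(OC)c(O[Si](C)(C)C)c2[C@@]1(C)CCCO[Si](CC)(CC)CC
F3 | step 10 | (3R,5S,6S)-1-iodo-6-methyl-5-(prop-1-en-2-yl)-3-(triethylsilyloxy)-6-[3-(triethylsilyloxy)propyl]cyclohex-1-ene | C=C(C)[C@@H]1C[C@@H](O[Si](CC)(CC)CC)C=C(I)[C@@]1(C)CCCO[Si](CC)(CC)CC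
F4 | step 10 | C9 alkenylcerium dichloride from 22 | C=C(C)[C@@H]1C[C@@H](O[Si](CC)(CC)CC)C=C([Ce](Cl)Cl)[C@@]1(C)CCCO[Si](CC)(CC)CC
F5 | step 14 | 3-[(1S,2S)-7-hydroxy-1-methyl-4,5,8-trioxo-6-(propan-2-yl)-2-(prop-1-en-2-yl)-1,2,3,4,5,8-hexahydronaphthalen-1-yl]propanoic acid | C=C(C)[C@@H]1CC(=O)C2=C(C(=O)C(O)=C(C(C)C)C2=O)[C@@]1(C)CCC(=O)O
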